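The route exploits the oxygen pattern of ring A. The ester carbon on C1, OH on C2 and C4, and CH3 on C6 mark it as a cyclised chain of four acetate units. Cutting the ring-A C1–C6 bond unfolds ring A into a 3,5,7-trioxooctanoyl chain that already hangs on the C4 oxygen of the fully substituted ring B. In one operation, aldol addition of chain C2 to the C7 ketone, loss of water and enolisation close ring A. This completes the depside skeleton with its hindered ester bond in place. The chain arrives as an acylketene released from a diketo-dioxinone, and the formyl groups at C3 and C5 of ring A come last.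

Key step: step 9

Remark on the chemistry: the target has no stereocentre, so none has to be set, and polycarbonyl compounds are drawn as keto tautomers although they are largely enolised.
Numbering used:
- Ring B: C1 (CO2Me), C2 (OMe), C3 (CH3), C4 (O-acyl), C5 (CH3), C6 (CH3).
- Ring A: C1 (C=O), C2 (OH), C3, C4 (OH), C5, C6 (CH3).
- Chain: C1 (ester carbonyl) to C8 (terminal CH3).

Step 1
Reactants: 1 2,2,6-trimethyl-4H-1,3-dioxin-4-one; 2 acetyl chloride
Product: 4 2,2-dimethyl-6-(2-oxopropyl)-4H-1,3-dioxin-4-one, via lithium dienolate 3 (not isolated)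
Conditions: 1 (2 equiv), LiN(SiMe3)2 (2 equiv), THF, −78 °C; then 2 (1 equiv), −78 → −20 °C; 1 M aq HCl
Reagents that add atoms: none
Why: Deprotonation of the C6 methyl group gives the cross-conjugated dienolate 3, which is acylated at its exocyclic γ-carbon by the acid chloride (vinylogous Claisen-type C-acylation), while the second equivalent of 3 takes up the acidic proton of 4 and is recovered as 1.

Step 2
Reactants: 4 2,2-dimethyl-6-(2-oxopropyl)-4H-1,3-dioxin-4-one; 5 N-methoxy-N-methylacetamide
Product: 7 2,2-dimethyl-6-(2,4-dioxopentyl)-4H-1,3-dioxin-4-one, via dilithium dianion 6 (not isolated)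
Conditions: LiN(i-Pr)2 (2.2 equiv), THF, −78 → −40 °C; then 5, −78 → −10 °C; 1 M aq HCl to pH 3
Reagents that add atoms: none
Why: Two deprotonations give dianion 6, whose last-formed terminal carbanion is the most nucleophilic site and adds to the amide (Weinreb ketone synthesis with a 1,3-dicarbonyl dianion), the chelated tetrahedral adduct holding until the acidic quench so that neither over-addition nor proton transfer from the product can interfere.

Step 3
Reactants: 8 methyl 2,4-dihydroxy-3,6-dimethylbenzoate (atraric acid)
Product: 10 methyl 5-formyl-2,4-dihydroxy-3,6-dimethylbenzoate, via alpha-chloro ether 9 (not isolated)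
Conditions: Cl2CHOMe (1.5 equiv), TiCl4 (3 equiv), CH2Cl2, 0 °C → rt; then 1 M aq HCl
Reagents that add atoms: dichloromethyl methyl ether, COC(Cl)Cl; water, O
Why: Rieche formylation can only strike C5, the single free ring position, which lies ortho to the C4 hydroxyl and para to the C2 hydroxyl, and hydrolysis of 9 on work-up releases the aldehyde.

Step 4
Reactants: 10 methyl 5-formyl-2,4-dihydroxy-3,6-dimethylbenzoate
Product: 12 methyl 2,4-dihydroxy-3,5,6-trimethylbenzoate, via benzylic alcohol 11 (not isolated)
Conditions: H2 (3 bar), 10% Pd/C, AcOH, cat. HCl, 40 °C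
Reagents that add atoms: none
Why: Catalytic hydrogenation to 11 followed by acid-assisted benzylic hydrogenolysis, easy because the ortho and para hydroxyls stabilise the benzylic cation, turns CHO into CH3 without touching the hindered ester.

Step 5
Reactants: 12 methyl 2,4-dihydroxy-3,5,6-trimethylbenzoate
Product: 13 methyl 4-(benzyloxy)-2-hydroxy-3,5,6-trimethylbenzoate
Conditions: BnBr (1.05 equiv), K2CO3 (1.2 equiv), acetone, reflux
Reagents that add atoms: benzyl bromide, BrCc1ccccc1
Why: Williamson ether synthesis should select the C4 hydroxyl because the C2 hydroxyl is locked in a hydrogen bond to the ester carbonyl and is ionised far less readily.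

Step 6
Reactants: 13 methyl 4-(benzyloxy)-2-hydroxy-3,5,6-trimethylbenzoate
Product: 14 methyl 4-(benzyloxy)-2-methoxy-3,5,6-trimethylbenzoate
Conditions: MeI (4 equiv), K2CO3 (3 equiv), DMF, 50 °C
Reagents that add atoms: iodomethane, CI
Why: Williamson O-methylation with excess reagent in a dipolar aprotic solvent breaks the chelate and alkylates the only hydroxyl that is left.

Step 7
Reactants: 14 methyl 4-(benzyloxy)-2-methoxy-3,5,6-trimethylbenzoate
Product: 15 methyl 4-hydroxy-2-methoxy-3,5,6-trimethylbenzoate
Conditions: H2 (1 bar), 10% Pd/C, EtOAc, rt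
Reagents that add atoms: none
Why: Hydrogenolysis of the benzyl aryl ether frees the C4 phenol, and nothing else in 14 is reducible under these conditions.

Step 8
Reactants: 7 2,2-dimethyl-6-(2,4-dioxopentyl)-4H-1,3-dioxin-4-one; 15 methyl 4-hydroxy-2-methoxy-3,5,6-trimethylbenzoate
Product: 17 3-methoxy-4-(methoxycarbonyl)-2,5,6-trimethylphenyl 3,5,7-trioxooctanoate, via acylketene 16 (not isolated)
Conditions: 15 (2 equiv, 1 M in toluene), 110 °C; 7 added over 1 h by syringe pump; cooled at once; crude 17 with the surplus 15 carried on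
Reagents that add atoms: none
Why: Retro-hetero-Diels–Alder loss of acetone gives acylketene 16, and phenols add to acylketenes through a planar, sterically undemanding six-centre transition state, so the di-ortho-methyl phenol 15 should be acylated if its concentration is kept high enough to outrun capture of the ketene by its own C5 enol.

Step 9
Reactants: 17 3-methoxy-4-(methoxycarbonyl)-2,5,6-trimethylphenyl 3,5,7-trioxooctanoate
Product: 19 methyl 4-[(2,4-dihydroxy-6-methylbenzoyl)oxy]-2-methoxy-3,5,6-trimethylbenzoate, via aldol carbinol 18 (not isolated)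
Conditions: Et3N (2 equiv), CH2Cl2, 0 °C → rt; then HCl (4 M in dioxane, 3 equiv), 0 °C → rt; surplus 15 recovered by chromatography
Reagents that add atoms: none
Why: Et3N ionises the polyketone reversibly: the C4 and C6 methylenes, each between two ketones, give up their protons first, but proton exchange also populates the C2 enolate of the β-keto ester, the only carbon nucleophile reachable with a weak base that has a ketone at six-ring distance. Addition of C2 to the C7 methyl ketone forms the ring-A C1–C6 bond in a 6-(enolendo)-exo-trig closure and gives carbinol 18; acid then removes water and the C3 and C5 ketones enolise, so that aromatisation makes the sequence irreversible. The closest known reaction type is the biomimetic aldol aromatisation of 3,5,7-triketo esters to resorcylates, which is established for esters made by acylketene capture. The two stereocentres of 18 form without control and are erased on aromatisation, so no element of stereocontrol is needed. The step needs chemoselectivity for attack at C7 over acyl substitution at C1 by C6 (Claisen closure) or by the C5 enol oxygen (2-pyrone formation), both of which would expel phenol 15; the C3 and C5 methyl groups of ring B flank the ester oxygen and screen that carbonyl, whereas C7 is an unhindered methyl ketone. A weak amine in an aprotic, alcohol-free medium keeps the enolate concentration low and so slows E1cB loss of the phenoxide, leaves the C8 methyl un-ionised so that the alternative C8-to-C3 aldol is excluded, and the surplus 15 carried over can re-add to any ketene that is set free.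

Step 10
Reactants: 19 methyl 4-[(2,4-dihydroxy-6-methylbenzoyl)oxy]-2-methoxy-3,5,6-trimethylbenzoate
Product: 21 methyl 4-[(3,5-diformyl-2,4-dihydroxy-6-methylbenzoyl)oxy]-2-methoxy-3,5,6-trimethylbenzoate, via bis-aldimine 20 (not isolated)
Conditions: (CH2)6N4 (4 equiv), CF3CO2H, 75 °C; then 4 M aq HCl, rt
Reagents that add atoms: hexamethylenetetramine, C1N2CN3CN1CN(C2)C3; water, O
Why: In this double Duff reaction C3 and C5 of ring A are the only unsubstituted aromatic positions of 19 and both lie ortho to a hydroxyl, and because each new carbon is attached at the benzylamine level and becomes a carbonyl only on hydrolysis of 20, the first substitution does not shut down the second, as in the known exhaustive formylation of hydroxybenzoates and resorcinols.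

Compound list
1 | 2,2,6-trimethyl-4H-1,3-dioxin-4-one | CC1=CC(=O)OC(C)(C)O1 | starting material
2 | acetyl chloride | CC(=O)Cl | starting material
3 | lithium 2,2-dimethyl-6-methylidene-6H-1,3-dioxin-4-olate (dienolate of 1) | [Li+].C=C1C=C([O-])OC(C)(C)O1 | intermediate
4 | 2,2-dimethyl-6-(2-oxopropyl)-4H-1,3-dioxin-4-one | CC(=O)CC1=CC(=O)OC(C)(C)O1 | intermediate
5 | N-methoxy-N-methylacetamide | CC(=O)N(C)OC | starting material
6 | dilithium dianion of 4 (ring dienolate plus terminal enolate of the side-chain ketone) | [Li+].[Li+].C=C([O-])C=C1C=C([O-])OC(C)(C)O1 | intermediate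
7 | 2,2-dimethyl-6-(2,4-dioxopentyl)-4H-1,3-dioxin-4-one | CC(=O)CC(=O)CC1=CC(=O)OC(C)(C)O1 | intermediate
8 | methyl 2,4-dihydroxy-3,6-dimethylbenzoate (atraric acid) | COC(=O)c1c(C)cc(O)c(C)c1O | starting material
9 | methyl 5-[chloro(methoxy)methyl]-2,4-dihydroxy-3,6-dimethylbenzoate (racemic) | COC(=O)c1c(C)c(C(Cl)OC)c(O)c(C)c1O | intermediate
10 | methyl 5-formyl-2,4-dihydroxy-3,6-dimethylbenzoate | COC(=O)c1c(C)c(C=O)c(O)c(C)c1O | intermediate
11 | methyl 2,4-dihydroxy-5-(hydroxymethyl)-3,6-dimethylbenzoate | COC(=O)c1c(C)c(CO)c(O)c(C)c1O | intermediate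
12 | methyl 2,4-dihydroxy-3,5,6-trimethylbenzoate | COC(=O)c1c(C)c(C)c(O)c(C)c1O | intermediate
13 | methyl 4-(benzyloxy)-2-hydroxy-3,5,6-trimethylbenzoate | COC(=O)c1c(C)c(C)c(OCc2ccccc2)c(C)c1O | intermediate
14 | methyl 4-(benzyloxy)-2-methoxy-3,5,6-trimethylbenzoate | COC(=O)c1c(C)c(C)c(OCc2ccccc2)c(C)c1OC | intermediate
15 | methyl 4-hydroxy-2-methoxy-3,5,6-trimethylbenzoate | COC(=O)c1c(C)c(C)c(O)c(C)c1OC | intermediate
16 | 3,5,7-trioxooct-1-en-1-one (diketo acylketene) | CC(=O)CC(=O)CC(=O)C=C=O | intermediate
17 | 3-methoxy-4-(methoxycarbonyl)-2,5,6-trimethylphenyl 3,5,7-trioxooctanoate | CC(=O)CC(=O)CC(=O)CC(=O)Oc1c(C)c(C)c(C(=O)OC)c(OC)c1C | intermediate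
18 | 3-methoxy-4-(methoxycarbonyl)-2,5,6-trimethylphenyl 2-hydroxy-2-methyl-4,6-dioxocyclohexane-1-carboxylate (racemic mixture of diastereomers) | CC1(O)CC(=O)CC(=O)C1C(=O)Oc1c(C)c(C)c(C(=O)OC)c(OC)c1C | intermediate
19 | methyl 4-[(2,4-dihydroxy-6-methylbenzoyl)oxy]-2-methoxy-3,5,6-trimethylbenzoate | Cc1cc(O)cc(O)c1C(=O)Oc1c(C)c(C)c(C(=O)OC)c(OC)c1C | intermediate
20 | methyl 4-{[2,4-dihydroxy-3,5-bis(iminomethyl)-6-methylbenzoyl]oxy}-2-methoxy-3,5,6-trimethylbenzoate (imine stage drawn in its simplest, N-unsubstituted form) | Cc1c(C=N)c(O)c(C=N)c(O)c1C(=O)Oc1c(C)c(C)c(C(=O)OC)c(OC)c1C | intermediate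
21 | methyl 4-[(3,5-diformyl-2,4-dihydroxy-6-methylbenzoyl)oxy]-2-methoxy-3,5,6-trimethylbenzoate (CNP0217876.0) | COC(=O)c1c(C)c(C)c(OC(=O)c2c(C)c(C=O)c(O)c(C=O)c2O)c(C)c1OC | target

Total step count: 10
Longest linear sequence: 8 steps (8 to 21 through steps 3 to 10). Steps 1 and 2 form the short branch that joins at step 8.

Steps most likely to fail

Step 9. The ring-B phenoxide may be expelled faster than the aldol closes. This can happen by E1cB collapse of the C2 enolate back to the acylketene, or by acyl substitution at C1. The fallback sets out from 7 and 15 and comes back at 19.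
- The same C2-to-C7 aldol aromatisation is run on 7 itself (Et3N, CH2Cl2, rt). Here the carboxyl group is tied into the dioxinone and cannot leave. The product should be 7-hydroxy-2,2,5-trimethyl-4H-1,3-benzodioxin-4-one F1.
- The free phenol is capped (BnBr, K2CO3, acetone) so that it cannot compete as an acyl acceptor. This gives 7-(benzyloxy)-2,2,5-trimethyl-4H-1,3-benzodioxin-4-one F2.
- Irradiation at 300 nm in CH2Cl2 in the presence of 15 expels acetone. The ortho-quinoketene 3-(benzyloxy)-5-methyl-6-(oxomethylidene)cyclohexa-2,4-dien-1-one F3 then acylates the hindered phenol (photochemical quinoketene acylation).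
- The acylation product is methyl 4-{[4-(benzyloxy)-2-hydroxy-6-methylbenzoyl]oxy}-2-methoxy-3,5,6-trimethylbenzoate F4. Hydrogenolysis (H2, 10% Pd/C, EtOAc) then gives 19.

Step 8. The chain may be consumed before the hindered phenol is acylated. The causes would be internal capture of the ketene by the C5 enol oxygen, or thermal reversal of the phenol addition at 110 °C. The fallback sets out from 15 and comes back at 19.
- The ester bond is made by ordinary acylation with a small acid. Steglich esterification with but-2-ynoic acid (DCC, cat. DMAP, CH2Cl2, 0 °C) gives 3-methoxy-4-(methoxycarbonyl)-2,5,6-trimethylphenyl but-2-ynoate F5.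
- Ring A is then assembled by a Diels–Alder reaction with commercial 1-methoxy-1,3-bis(trimethylsilyloxy)buta-1,3-diene (3 equiv, xylene, 140 °C). The nucleophilic C4 terminus of the diene bonds to the methyl-bearing alkyne carbon.
- The cycloadduct is 3-methoxy-4-(methoxycarbonyl)-2,5,6-trimethylphenyl 6-methoxy-2-methyl-4,6-bis(trimethylsilyloxy)cyclohexa-1,4-diene-1-carboxylate F6. On treatment with dilute HCl in THF it loses methanol and both silyl groups and aromatises to 19.

Step 10. The second substitution may stall after the first. Acid-induced cleavage of the depside ester may also set in during prolonged heating in CF3CO2H. The fallback sets out from 19 and comes back at 21.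
- Both free positions are iodinated (N-iodosuccinimide, 2.2 equiv, MeCN, 0 °C → rt). This gives methyl 4-[(2,4-dihydroxy-3,5-diiodo-6-methylbenzoyl)oxy]-2-methoxy-3,5,6-trimethylbenzoate F7.
- A double Stille coupling under neutral conditions (Bu3SnCH=CH2, Pd(PPh3)4, toluene, 90 °C) gives methyl 4-[(3,5-diethenyl-2,4-dihydroxy-6-methylbenzoyl)oxy]-2-methoxy-3,5,6-trimethylbenzoate F8.
- Lemieux–Johnson cleavage (cat. OsO4, NaIO4, 2,6-lutidine, dioxane–water, rt) turns both vinyl groups into the formyl groups of 21.

Further compounds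
F1 | step 9 | 7-hydroxy-2,2,5-trimethyl-4H-1,3-benzodioxin-4-one | Cc1cc(O)cc2OC(C)(C)OC(=O)c12
F2 | step 9 | 7-(benzyloxy)-2,2,5-trimethyl-4H-1,3-benzodioxin-4-one | Cc1cc(OCc3ccccc3)cc2OC(C)(C)OC(=O)c12
F3 | step 9 | 3-(benzyloxy)-5-methyl-6-(oxomethylidene)cyclohexa-2,4-dien-1-one | O=C=C1C(C)=CC(OCc2ccccc2)=CC1=O
F4 | step 9 | methyl 4-{[4-(benzyloxy)-2-hydroxy-6-methylbenzoyl]oxy}-2-methoxy-3,5,6-trimethylbenzoate | Cc1cc(OCc2ccccc2)cc(O)c1C(=O)Oc1c(C)c(C)c(C(=O)OC)c(OC)c1C
F5 | step 8 | 3-methoxy-4-(methoxycarbonyl)-2,5,6-trimethylphenyl but-2-ynoate | CC#CC(=O)Oc1c(C)c(C)c(C(=O)OC)c(OC)c1C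
F6 | step 8 | 3-methoxy-4-(methoxycarbonyl)-2,5,6-trimethylphenyl 6-methoxy-2-methyl-4,6-bis(trimethylsilyloxy)cyclohexa-1,4-diene-1-carboxylate (racemic) | COC1(O[Si](C)(C)C)C=C(O[Si](C)(C)C)CC(C)=C1C(=O)Oc1c(C)c(C)c(C(=O)OC)c(OC)c1C
F7 | step 10 | methyl 4-[(2,4-dihydroxy-3,5-diiodo-6-methylbenzoyl)oxy]-2-methoxy-3,5,6-trimethylbenzoate | Cc1c(I)c(O)c(I)c(O)c1C(=O)Oc1c(C)c(C)c(C(=O)OC)c(OC)c1C
F8 | step 10 | methyl 4-[(3,5-diethenyl-2,4-dihydroxy-6-methylbenzoyl)oxy]-2-methoxy-3,5,6-trimethylbenzoate | Cc1c(C=C)c(O)c(C=C)c(O)c1C(=O)Oc1c(C)c(C)c(C(=O)OC)c(OC)c1C
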